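## Retrosynthetic overview

1. Target ⇐ MOM removal, carbamoylation of the two benzylic alcohols, and CH(OMe)2 → CHO → CHCl2 on a saturated [7.7]paracyclophane that already carries the 4-chlorobutyl chain.
2. Macrocycle (second and last ring formed) ⇐ head-to-tail olefin-metathesis cyclodimerisation (C4=C5, C17=C18) of two diene monomers that differ only in the side-chain terminus (CH2Cl or CH(OMe)2), then hydrogenation.
3. Each monomer ⇐ double methylenation of a lactol-aldehyde ⇐ DIBAL on a lactone-thioester ⇐ Cu-catalysed asymmetric conjugate addition of RMgBr (sets C7/C20) to one common aryl enethioate.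
4. Key C1–C2 bond, both stereocentres at once (first ring formed, a cis-γ-butyrolactone) ⇐ carbene-bound homoenolate of crotonaldehyde + the unhindered CHO of an aryl dialdehyde.
5. Dialdehyde ⇐ directed ortho-metalation/formylation of 3,5-bis(methoxymethoxy)benzaldehyde ⇐ 3,5-dihydroxybenzaldehyde.

Assumption: reagents written over the arrows (including Ph3P=CHC(O)SEt, the chiral triazolium chloride and Tol-BINAP) are purchased; macrocycle locants follow cylindrocyclophane numbering (bridges C1–C7 and C14–C20, benzene rings C8–C13 and C21–C26, oxygen on C1/C14, methyl on C2/C15, side chains on C7/C20).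

## Route

Step 1
Reactants: 1 3,5-dihydroxybenzaldehyde
Product: 2 3,5-bis(methoxymethoxy)benzaldehyde
Conditions: MOMCl (2.5 equiv), i-Pr2NEt (3 equiv), CH2Cl2, 0 °C → rt
Reagents that add atoms: chloromethyl methyl ether, COCCl
Why: Base-mediated O-alkylation of both phenols (MOM ether formation) is chemoselective beside the aldehyde and installs acid-labile groups that are also strong ortho-directors for the next step.

Step 2
Reactants: 2 3,5-bis(methoxymethoxy)benzaldehyde
Product: 6 2,6-bis(methoxymethoxy)benzene-1,4-dicarbaldehyde, via lithium aminoalkoxide 3 (not isolated), via aryllithium 4 (not isolated), via dilithium bis-aminoalkoxide 5 (not isolated)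
Conditions: 1-methylpiperazine/n-BuLi (1.1 equiv), THF, −20 °C; n-BuLi (1.3 equiv), 0 °C; DMF (3 equiv), −40 °C → rt; aq. NH4Cl
Reagents that add atoms: N,N-dimethylformamide, CN(C)C=O (the new CHO group of 6); lithium 4-methylpiperazin-1-ide, [Li]N1CCN(C)CC1 (atoms in 3, 4 and 5 only); n-butyllithium, [Li]CCCC (lithium in 4 and 5 only)
Why: In situ protection of the aldehyde as a lithium α-amino alkoxide (Comins protocol) allows directed ortho-metalation at the only carbon flanked by two OMOM groups, and formylation of the aryllithium by DMF followed by aqueous collapse of both aminals gives the dialdehyde without a separate protection step.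

Step 3
Reactants: 6 2,6-bis(methoxymethoxy)benzene-1,4-dicarbaldehyde; 7 (E)-but-2-enal
Product: 8 2,6-bis(methoxymethoxy)-4-[(2R,3S)-3-methyl-5-oxooxolan-2-yl]benzaldehyde
Conditions: 7 (1.5 equiv, slow addition), 2-mesityl-5a,10b-dihydro-4H,6H-indeno[2,1-b][1,2,4]triazolo[4,3-d][1,4]oxazin-2-ium chloride (single enantiomer, the antipode that gives 8; 10 mol%), DBU (10 mol%), THF/t-BuOH 10:1, rt; chromatography, then recrystallisation
Reagents that add atoms: none
Why: Proposed new method: the chiral triazolylidene adds to 7 to give a Breslow intermediate whose vinylogous form is a homoenolate (nucleophilic β-carbon), which attacks the unhindered, more electrophilic C4 aldehyde of 6 (the aldehyde between the two OMOM groups is shielded and deactivated) in a closed transition state organised by the enol O–H···O=C hydrogen bond that places aryl and methyl cis while the aminoindanol backbone blocks one face, so one C–C bond formation sets the carbinol carbon R and the methyl-bearing carbon S, and O-acylation of the resulting alkoxide by the acyl azolium closes the lactone and frees the carbene; the closest known reaction type is the NHC-catalysed homoenolate annulation of enals with aryl aldehydes (cis-selective but racemic with achiral carbenes) and its highly enantioselective chiral-triazolium versions with activated ketones.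

Step 4
Reactants: 8 2,6-bis(methoxymethoxy)-4-[(2R,3S)-3-methyl-5-oxooxolan-2-yl]benzaldehyde
Product: 9 S-ethyl (2E)-3-{2,6-bis(methoxymethoxy)-4-[(2R,3S)-3-methyl-5-oxooxolan-2-yl]phenyl}prop-2-enethioate
Conditions: Ph3P=CHC(O)SEt (1.3 equiv), toluene, 80 °C
Reagents that add atoms: S-ethyl (triphenyl-λ5-phosphanylidene)ethanethioate, CCSC(=O)C=P(c1ccccc1)(c1ccccc1)c1ccccc1
Why: Wittig olefination with a stabilised acyl ylide occurs only at the remaining aldehyde (the lactone is inert to it) and gives the E-enethioate because oxaphosphetane formation is reversible for stabilised ylides.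

Step 5
Reactants: 9 S-ethyl (2E)-3-{2,6-bis(methoxymethoxy)-4-[(2R,3S)-3-methyl-5-oxooxolan-2-yl]phenyl}prop-2-enethioate; 10 1-bromo-4-chlorobutane
Product: 12 S-ethyl (3R)-3-{2,6-bis(methoxymethoxy)-4-[(2R,3S)-3-methyl-5-oxooxolan-2-yl]phenyl}-7-chloroheptanethioate, via (4-chlorobutyl)magnesium bromide 11 (not isolated)
Conditions: 10, Mg, Et2O, rt (gives 11); then 9, CuI (5 mol%), Tol-BINAP (6 mol%; the antipode that gives 3R), t-BuOMe, −75 °C; aq. NH4Cl
Reagents that add atoms: magnesium, [Mg] (in 11 only)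
Why: Cu-catalysed asymmetric conjugate addition of a Grignard reagent to an α,β-unsaturated thioester delivers the 4-chlorobutyl group to one face of the β-carbon under ligand control and so sets the benzylic centre as 3R, while at −75 °C the Grignard reagent (formed selectively at the C–Br bond of 10) attacks neither the lactone nor the thioester carbonyl.

Step 6
Reactants: 12 S-ethyl (3R)-3-{2,6-bis(methoxymethoxy)-4-[(2R,3S)-3-methyl-5-oxooxolan-2-yl]phenyl}-7-chloroheptanethioate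
Product: 13 (3R)-7-chloro-3-{4-[(2R,3S)-5-hydroxy-3-methyloxolan-2-yl]-2,6-bis(methoxymethoxy)phenyl}heptanal
Conditions: i-Bu2AlH (2.5 equiv), CH2Cl2, −78 °C; aq. KNaC4H4O6
Reagents that add atoms: none
Why: DIBAL partial reduction stops at the aluminium hemithioacetal and lactol alkoxide stage at −78 °C, so work-up releases the aldehyde and the lactol (anomer mixture) in one operation without touching the three set stereocentres.

Step 7
Reactants: 13 (3R)-7-chloro-3-{4-[(2R,3S)-5-hydroxy-3-methyloxolan-2-yl]-2,6-bis(methoxymethoxy)phenyl}heptanal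
Product: 14 (1R,2S)-1-{4-[(4R)-8-chlorooct-1-en-4-yl]-3,5-bis(methoxymethoxy)phenyl}-2-methylpent-4-en-1-ol
Conditions: Ph3PCH3Br (5 equiv), KOtBu (4.8 equiv), THF, 0 °C → rt
Reagents that add atoms: methyltriphenylphosphonium bromide, C[P+](c1ccccc1)(c1ccccc1)c1ccccc1.[Br-] (the two terminal =CH2 carbons)
Why: Double Wittig methylenation with excess non-stabilised ylide converts the free aldehyde and the ring-opened lactol (its hydroxy aldehyde form under basic conditions) into two terminal alkenes, and no stereocentre is α to a carbonyl so none can epimerise.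

Step 8
Reactants: 9 S-ethyl (2E)-3-{2,6-bis(methoxymethoxy)-4-[(2R,3S)-3-methyl-5-oxooxolan-2-yl]phenyl}prop-2-enethioate; 15 4-bromo-1,1-dimethoxybutane
Product: 17 S-ethyl (3R)-3-{2,6-bis(methoxymethoxy)-4-[(2R,3S)-3-methyl-5-oxooxolan-2-yl]phenyl}-7,7-dimethoxyheptanethioate, via (4,4-dimethoxybutyl)magnesium bromide 16 (not isolated)
Conditions: 15, Mg, THF, 40 °C (gives 16); then 9, CuI (5 mol%), Tol-BINAP (6 mol%; same antipode as in step 5), t-BuOMe, −75 °C; aq. NH4Cl
Reagents that add atoms: magnesium, [Mg] (in 16 only)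
Why: The same Cu-catalysed asymmetric conjugate addition to the enethioate sets the benzylic centre as 3R under ligand control, now with a Grignard reagent whose dimethyl acetal masks the aldehyde needed later for the CHCl2 group.

Step 9
Reactants: 17 S-ethyl (3R)-3-{2,6-bis(methoxymethoxy)-4-[(2R,3S)-3-methyl-5-oxooxolan-2-yl]phenyl}-7,7-dimethoxyheptanethioate
Product: 18 (3R)-3-{4-[(2R,3S)-5-hydroxy-3-methyloxolan-2-yl]-2,6-bis(methoxymethoxy)phenyl}-7,7-dimethoxyheptanal
Conditions: i-Bu2AlH (2.5 equiv), CH2Cl2, −78 °C; aq. KNaC4H4O6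
Reagents that add atoms: none
Why: DIBAL partial reduction of thioester and lactone at −78 °C gives aldehyde and lactol after a neutral tartrate work-up that the dimethyl acetal survives.

Step 10
Reactants: 18 (3R)-3-{4-[(2R,3S)-5-hydroxy-3-methyloxolan-2-yl]-2,6-bis(methoxymethoxy)phenyl}-7,7-dimethoxyheptanal
Product: 19 (1R,2S)-1-{4-[(4R)-8,8-dimethoxyoct-1-en-4-yl]-3,5-bis(methoxymethoxy)phenyl}-2-methylpent-4-en-1-ol
Conditions: Ph3PCH3Br (5 equiv), KOtBu (4.8 equiv), THF, 0 °C → rt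
Reagents that add atoms: methyltriphenylphosphonium bromide, C[P+](c1ccccc1)(c1ccccc1)c1ccccc1.[Br-] (the two terminal =CH2 carbons)
Why: Double Wittig methylenation of aldehyde and lactol gives the second diene monomer under basic conditions that leave the acetal and all stereocentres untouched.

Step 11
Reactants: 14 (1R,2S)-1-{4-[(4R)-8-chlorooct-1-en-4-yl]-3,5-bis(methoxymethoxy)phenyl}-2-methylpent-4-en-1-ol; 19 (1R,2S)-1-{4-[(4R)-8,8-dimethoxyoct-1-en-4-yl]-3,5-bis(methoxymethoxy)phenyl}-2-methylpent-4-en-1-ol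
Product: 20 (1R,2S,4E,7R,14R,15S,17E,20R)-7-(4-chlorobutyl)-20-(4,4-dimethoxybutyl)-9,13,22,26-tetrakis(methoxymethoxy)-2,15-dimethyl[7.7]paracyclophane-4,17-diene-1,14-diol
Conditions: 14 + 19 (1:1), second-generation Grubbs catalyst RuCl2(=CHPh)(PCy3)(H2IMes) (10 mol%), CH2Cl2 (5 mM), 40 °C; chromatography on Et3N-buffered silica
Reagents that add atoms: none
Why: Ru-catalysed cross-metathesis followed by ring-closing metathesis is reversible, so the mixture is funnelled to the least strained head-to-tail [7.7]paracyclophane with E-alkenes, the unsymmetrical pair forming in the statistical share of about one half and being separated from the less polar and the more polar homodimer.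

Step 12
Reactants: 20 (1R,2S,4E,7R,14R,15S,17E,20R)-7-(4-chlorobutyl)-20-(4,4-dimethoxybutyl)-9,13,22,26-tetrakis(methoxymethoxy)-2,15-dimethyl[7.7]paracyclophane-4,17-diene-1,14-diol
Product: 21 (1R,2S,7S,14R,15S,20S)-7-(4-chlorobutyl)-20-(4,4-dimethoxybutyl)-9,13,22,26-tetrakis(methoxymethoxy)-2,15-dimethyl[7.7]paracyclophane-1,14-diol
Conditions: H2 (1 atm), PtO2 (10 mol%), EtOAc, rt
Reagents that add atoms: none
Why: Heterogeneous hydrogenation over PtO2 in neutral ethyl acetate saturates the two disubstituted alkenes while alkyl chloride, acetal, MOM ethers and benzylic alcohols are left alone (the C7/C20 descriptors change from R to S only because the ring chain loses CIP priority).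

Step 13
Reactants: 21 (1R,2S,7S,14R,15S,20S)-7-(4-chlorobutyl)-20-(4,4-dimethoxybutyl)-9,13,22,26-tetrakis(methoxymethoxy)-2,15-dimethyl[7.7]paracyclophane-1,14-diol
Product: 22 (1R,2S,7S,14R,15S,20S)-7-(4-chlorobutyl)-9,13,22,26-tetrakis(methoxymethoxy)-2,15-dimethyl-20-(4-oxobutyl)[7.7]paracyclophane-1,14-diol
Conditions: LiBF4 (3 equiv), MeCN/H2O 50:1, rt
Reagents that add atoms: water, O (the aldehyde oxygen)
Why: Mild acetal hydrolysis with LiBF4 in wet acetonitrile cleaves the acyclic dimethyl acetal much faster than the aryl MOM ethers and does not touch the benzylic alcohols.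

Step 14
Reactants: 22 (1R,2S,7S,14R,15S,20S)-7-(4-chlorobutyl)-9,13,22,26-tetrakis(methoxymethoxy)-2,15-dimethyl-20-(4-oxobutyl)[7.7]paracyclophane-1,14-diol
Product: 24 (1R,2S,7S,14R,15S,20S)-7-(4-chlorobutyl)-20-(4,4-dichlorobutyl)-9,13,22,26-tetrakis(methoxymethoxy)-2,15-dimethyl[7.7]paracyclophane-1,14-diol, via hydrazone 23 (not isolated)
Conditions: N2H4·H2O (10 equiv), EtOH, 0 °C → rt, 30 min, evaporate; then CuCl2 (6 equiv), Et3N (3 equiv), MeOH, 0 °C → rt
Reagents that add atoms: hydrazine hydrate, NN.O (both nitrogen atoms of 23 only); copper dichloride, Cl[Cu]Cl (both chlorine atoms of the CHCl2 group)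
Why: Hydrazone formation followed by CuCl2 oxidation (Takeda gem-dichlorination) passes through a diazoalkane that is chlorinated twice with loss of N2, a sequence run in methanol and therefore tolerant of the free alcohols, the MOM ethers and the primary chloride.

Step 15
Reactants: 24 (1R,2S,7S,14R,15S,20S)-7-(4-chlorobutyl)-20-(4,4-dichlorobutyl)-9,13,22,26-tetrakis(methoxymethoxy)-2,15-dimethyl[7.7]paracyclophane-1,14-diol
Product: 26 (1R,2S,7S,14R,15S,20S)-7-(4-chlorobutyl)-20-(4,4-dichlorobutyl)-9,13,22,26-tetrakis(methoxymethoxy)-2,15-dimethyl[7.7]paracyclophane-1,14-diyl dicarbamate, via bis(trichloroacetylcarbamate) 25 (not isolated)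
Conditions: Cl3CC(O)NCO (3 equiv), CH2Cl2, 0 °C; then K2CO3 (cat.), MeOH, rt
Reagents that add atoms: trichloroacetyl isocyanate, O=C=NC(=O)C(Cl)(Cl)Cl (the C(=O)N unit of each carbamate; the trichloroacetyl part stays in 25 only)
Why: Acylation of both hindered secondary alcohols by the highly electrophilic trichloroacetyl isocyanate and methanolysis of the N-trichloroacetyl groups (Kočovský carbamate synthesis) gives the primary carbamates with retention because no C–O bond at C1 or C14 is broken.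

Step 16
Reactants: 26 (1R,2S,7S,14R,15S,20S)-7-(4-chlorobutyl)-20-(4,4-dichlorobutyl)-9,13,22,26-tetrakis(methoxymethoxy)-2,15-dimethyl[7.7]paracyclophane-1,14-diyl dicarbamate
Product: 27 (1R,2S,7S,14R,15S,20S)-7-(4-chlorobutyl)-20-(4,4-dichlorobutyl)-9,13,22,26-tetrahydroxy-2,15-dimethyl[7.7]paracyclophane-1,14-diyl dicarbamate
Conditions: HCl (3 M in MeOH), 0 °C → rt
Reagents that add atoms: none
Why: Acid-catalysed transacetalisation to methanol removes the four aryl MOM ethers under conditions that neither ionise the benzylic carbamates (the meta oxygens destabilise the cation) nor affect the alkyl chlorides, giving the target.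

## Compound list

1 | 3,5-dihydroxybenzaldehyde | O=Cc1cc(O)cc(O)c1 | starting material
2 | 3,5-bis(methoxymethoxy)benzaldehyde | COCOc1cc(C=O)cc(OCOC)c1 | intermediate
3 | lithium [3,5-bis(methoxymethoxy)phenyl](4-methylpiperazin-1-yl)methanolate | COCOc1cc(cc(OCOC)c1)C(O[Li])N1CCN(C)CC1 | intermediate (not isolated)
4 | lithium [4-lithio-3,5-bis(methoxymethoxy)phenyl](4-methylpiperazin-1-yl)methanolate | COCOc1cc(cc(OCOC)c1[Li])C(O[Li])N1CCN(C)CC1 | intermediate (not isolated)
5 | lithium {4-[(dimethylamino)(lithiooxy)methyl]-3,5-bis(methoxymethoxy)phenyl}(4-methylpiperazin-1-yl)methanolate | COCOc1cc(cc(OCOC)c1C(O[Li])N(C)C)C(O[Li])N1CCN(C)CC1 | intermediate (not isolated)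
6 | 2,6-bis(methoxymethoxy)benzene-1,4-dicarbaldehyde | COCOc1cc(C=O)cc(OCOC)c1C=O | intermediate
7 | (E)-but-2-enal | C/C=C/C=O | starting material
8 | 2,6-bis(methoxymethoxy)-4-[(2R,3S)-3-methyl-5-oxooxolan-2-yl]benzaldehyde | COCOc1cc(cc(OCOC)c1C=O)[C@@H]1OC(=O)C[C@@H]1C | intermediate
9 | S-ethyl (2E)-3-{2,6-bis(methoxymethoxy)-4-[(2R,3S)-3-methyl-5-oxooxolan-2-yl]phenyl}prop-2-enethioate | CCSC(=O)/C=C/c1c(OCOC)cc(cc1OCOC)[C@@H]1OC(=O)C[C@@H]1C | intermediate
10 | 1-bromo-4-chlorobutane | ClCCCCBr | starting material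
11 | (4-chlorobutyl)magnesium bromide | ClCCCC[Mg]Br | intermediate (not isolated)
12 | S-ethyl (3R)-3-{2,6-bis(methoxymethoxy)-4-[(2R,3S)-3-methyl-5-oxooxolan-2-yl]phenyl}-7-chloroheptanethioate | CCSC(=O)C[C@@H](CCCCCl)c1c(OCOC)cc(cc1OCOC)[C@@H]1OC(=O)C[C@@H]1C | intermediate
13 | (3R)-7-chloro-3-{4-[(2R,3S)-5-hydroxy-3-methyloxolan-2-yl]-2,6-bis(methoxymethoxy)phenyl}heptanal (lactol anomers) | O=CC[C@@H](CCCCCl)c1c(OCOC)cc(cc1OCOC)[C@@H]1OC(O)C[C@@H]1C | intermediate
14 | (1R,2S)-1-{4-[(4R)-8-chlorooct-1-en-4-yl]-3,5-bis(methoxymethoxy)phenyl}-2-methylpent-4-en-1-ol | C=CC[C@@H](CCCCCl)c1c(OCOC)cc(cc1OCOC)[C@H](O)[C@@H](C)CC=C | intermediate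
15 | 4-bromo-1,1-dimethoxybutane | COC(CCCBr)OC | starting material
16 | (4,4-dimethoxybutyl)magnesium bromide | COC(CCC[Mg]Br)OC | intermediate (not isolated)
17 | S-ethyl (3R)-3-{2,6-bis(methoxymethoxy)-4-[(2R,3S)-3-methyl-5-oxooxolan-2-yl]phenyl}-7,7-dimethoxyheptanethioate | CCSC(=O)C[C@@H](CCCC(OC)OC)c1c(OCOC)cc(cc1OCOC)[C@@H]1OC(=O)C[C@@H]1C | intermediate
18 | (3R)-3-{4-[(2R,3S)-5-hydroxy-3-methyloxolan-2-yl]-2,6-bis(methoxymethoxy)phenyl}-7,7-dimethoxyheptanal (lactol anomers) | O=CC[C@@H](CCCC(OC)OC)c1c(OCOC)cc(cc1OCOC)[C@@H]1OC(O)C[C@@H]1C | intermediate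
19 | (1R,2S)-1-{4-[(4R)-8,8-dimethoxyoct-1-en-4-yl]-3,5-bis(methoxymethoxy)phenyl}-2-methylpent-4-en-1-ol | C=CC[C@@H](CCCC(OC)OC)c1c(OCOC)cc(cc1OCOC)[C@H](O)[C@@H](C)CC=C | intermediate
20 | (1R,2S,4E,7R,14R,15S,17E,20R)-7-(4-chlorobutyl)-20-(4,4-dimethoxybutyl)-9,13,22,26-tetrakis(methoxymethoxy)-2,15-dimethyl[7.7]paracyclophane-4,17-diene-1,14-diol | C[C@H]1C/C=C/C[C@@H](CCCCCl)c2c(OCOC)cc(cc2OCOC)[C@H](O)[C@@H](C)C/C=C/C[C@@H](CCCC(OC)OC)c2c(OCOC)cc(cc2OCOC)[C@@H]1O | intermediate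
21 | (1R,2S,7S,14R,15S,20S)-7-(4-chlorobutyl)-20-(4,4-dimethoxybutyl)-9,13,22,26-tetrakis(methoxymethoxy)-2,15-dimethyl[7.7]paracyclophane-1,14-diol | C[C@H]1CCCC[C@@H](CCCCCl)c2c(OCOC)cc(cc2OCOC)[C@H](O)[C@@H](C)CCCC[C@@H](CCCC(OC)OC)c2c(OCOC)cc(cc2OCOC)[C@@H]1O | intermediate
22 | (1R,2S,7S,14R,15S,20S)-7-(4-chlorobutyl)-9,13,22,26-tetrakis(methoxymethoxy)-2,15-dimethyl-20-(4-oxobutyl)[7.7]paracyclophane-1,14-diol | C[C@H]1CCCC[C@@H](CCCCCl)c2c(OCOC)cc(cc2OCOC)[C@H](O)[C@@H](C)CCCC[C@@H](CCCC=O)c2c(OCOC)cc(cc2OCOC)[C@@H]1O | intermediate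
23 | (1R,2S,7S,14R,15S,20S)-7-(4-chlorobutyl)-20-(4-hydrazinylidenebutyl)-9,13,22,26-tetrakis(methoxymethoxy)-2,15-dimethyl[7.7]paracyclophane-1,14-diol | C[C@H]1CCCC[C@@H](CCCCCl)c2c(OCOC)cc(cc2OCOC)[C@H](O)[C@@H](C)CCCC[C@@H](CCCC=NN)c2c(OCOC)cc(cc2OCOC)[C@@H]1O | intermediate (not isolated)
24 | (1R,2S,7S,14R,15S,20S)-7-(4-chlorobutyl)-20-(4,4-dichlorobutyl)-9,13,22,26-tetrakis(methoxymethoxy)-2,15-dimethyl[7.7]paracyclophane-1,14-diol | C[C@H]1CCCC[C@@H](CCCCCl)c2c(OCOC)cc(cc2OCOC)[C@H](O)[C@@H](C)CCCC[C@@H](CCCC(Cl)Cl)c2c(OCOC)cc(cc2OCOC)[C@@H]1O | intermediate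
25 | (1R,2S,7S,14R,15S,20S)-7-(4-chlorobutyl)-20-(4,4-dichlorobutyl)-9,13,22,26-tetrakis(methoxymethoxy)-2,15-dimethyl[7.7]paracyclophane-1,14-diyl bis[(trichloroacetyl)carbamate] | C[C@H]1CCCC[C@@H](CCCCCl)c2c(OCOC)cc(cc2OCOC)[C@H](OC(=O)NC(=O)C(Cl)(Cl)Cl)[C@@H](C)CCCC[C@@H](CCCC(Cl)Cl)c2c(OCOC)cc(cc2OCOC)[C@@H]1OC(=O)NC(=O)C(Cl)(Cl)Cl | intermediate (not isolated)
26 | (1R,2S,7S,14R,15S,20S)-7-(4-chlorobutyl)-20-(4,4-dichlorobutyl)-9,13,22,26-tetrakis(methoxymethoxy)-2,15-dimethyl[7.7]paracyclophane-1,14-diyl dicarbamate | C[C@H]1CCCC[C@@H](CCCCCl)c2c(OCOC)cc(cc2OCOC)[C@H](OC(N)=O)[C@@H](C)CCCC[C@@H](CCCC(Cl)Cl)c2c(OCOC)cc(cc2OCOC)[C@@H]1OC(N)=O | intermediate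
27 | (1R,2S,7S,14R,15S,20S)-7-(4-chlorobutyl)-20-(4,4-dichlorobutyl)-9,13,22,26-tetrahydroxy-2,15-dimethyl[7.7]paracyclophane-1,14-diyl dicarbamate (CNP0310589.1) | C[C@H]1CCCC[C@@H](CCCCCl)c2c(O)cc(cc2O)[C@H](OC(N)=O)[C@@H](C)CCCC[C@@H](CCCC(Cl)Cl)c2c(O)cc(cc2O)[C@@H]1OC(N)=O | target

## Step count

Total steps: 16 (steps 5–7 and 8–10 are two parallel three-step branches from 9).
Longest linear sequence: 13 (1 → 2 → 6 → 8 → 9 → 12 → 13 → 14 → 20 → 21 → 22 → 24 → 26 → 27).

## Three steps most likely to fail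

**Step 3.** High enantioselectivity in a carbene-homoenolate annulation of crotonaldehyde with a simple aryl aldehyde is unproven. Enal self-annulation, benzoin chemistry and a cis:trans ratio of only about 4–5:1 are further risks, as is the choice between the two aldehydes of 6.

**Step 5 (and its twin, step 8).** The β-carbon carries an aryl group with two ortho OMOM substituents, and a lactone has to survive the Grignard reagent, so conversion or ee may be poor.

The fallback sets out from 8 and comes back at 12 (and, with Grignard 16, at 17), replacing catalyst control by auxiliary control. Wittig reaction of 8 with (4R)-4-phenyl-3-[(triphenyl-λ5-phosphanylidene)acetyl]-1,3-oxazolidin-2-one gives (4R)-3-[(2E)-3-{2,6-bis(methoxymethoxy)-4-[(2R,3S)-3-methyl-5-oxooxolan-2-yl]phenyl}prop-2-enoyl]-4-phenyl-1,3-oxazolidin-2-one F1. Grignard 11 with CuBr·SMe2 (THF, −40 °C) adds to the Mg-chelated syn-s-cis imide from the face opposite the phenyl group to give (4R)-3-[(3R)-3-{2,6-bis(methoxymethoxy)-4-[(2R,3S)-3-methyl-5-oxooxolan-2-yl]phenyl}-7-chloroheptanoyl]-4-phenyl-1,3-oxazolidin-2-one F2. EtSLi (EtSH, n-BuLi, THF, 0 °C) exchanges the auxiliary for the thioester and returns 12. With Grignard 16, F1 gives (4R)-3-[(3R)-3-{2,6-bis(methoxymethoxy)-4-[(2R,3S)-3-methyl-5-oxooxolan-2-yl]phenyl}-7,7-dimethoxyheptanoyl]-4-phenyl-1,3-oxazolidin-2-one F3 and then 17.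

**Step 11.** The mixed cyclodimerisation is statistical (half of the material at best), and the three macrocycles may separate poorly or be accompanied by oligomers.

The fallback sets out from 19 and comes back at 24. It dimerises one monomer only and breaks the symmetry at the chlorine level afterwards.

- 19 alone is cyclodimerised with the same Ru catalyst to (1R,2S,4E,7R,14R,15S,17E,20R)-7,20-bis(4,4-dimethoxybutyl)-9,13,22,26-tetrakis(methoxymethoxy)-2,15-dimethyl[7.7]paracyclophane-4,17-diene-1,14-diol F4.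
- H2/PtO2 gives (1R,2S,7S,14R,15S,20S)-7,20-bis(4,4-dimethoxybutyl)-9,13,22,26-tetrakis(methoxymethoxy)-2,15-dimethyl[7.7]paracyclophane-1,14-diol F5.
- LiBF4 in wet MeCN gives (1R,2S,7S,14R,15S,20S)-9,13,22,26-tetrakis(methoxymethoxy)-2,15-dimethyl-7,20-bis(4-oxobutyl)[7.7]paracyclophane-1,14-diol F6.
- Hydrazine gives (1R,2S,7S,14R,15S,20S)-7,20-bis(4-hydrazinylidenebutyl)-9,13,22,26-tetrakis(methoxymethoxy)-2,15-dimethyl[7.7]paracyclophane-1,14-diol F7, and CuCl2/Et3N converts it into (1R,2S,7S,14R,15S,20S)-7,20-bis(4,4-dichlorobutyl)-9,13,22,26-tetrakis(methoxymethoxy)-2,15-dimethyl[7.7]paracyclophane-1,14-diol F8.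
- One CHCl2 group is then reduced to CH2Cl with Bu3SnH (1.0 equiv, AIBN cat., benzene, 80 °C). A gem-dichloride loses its first chlorine much faster than a primary chloride loses its only one, and because the bis(dichloride) is C2-symmetric either group gives 24, which is separated from unreacted and doubly reduced material.

Further compounds
F1 | step 5 | (4R)-3-[(2E)-3-{2,6-bis(methoxymethoxy)-4-[(2R,3S)-3-methyl-5-oxooxolan-2-yl]phenyl}prop-2-enoyl]-4-phenyl-1,3-oxazolidin-2-one | O=C1OC[C@@H](c2ccccc2)N1C(=O)/C=C/c1c(OCOC)cc(cc1OCOC)[C@@H]1OC(=O)C[C@@H]1C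
F2 | step 5 | (4R)-3-[(3R)-3-{2,6-bis(methoxymethoxy)-4-[(2R,3S)-3-methyl-5-oxooxolan-2-yl]phenyl}-7-chloroheptanoyl]-4-phenyl-1,3-oxazolidin-2-one | O=C1OC[C@@H](c2ccccc2)N1C(=O)C[C@@H](CCCCCl)c1c(OCOC)cc(cc1OCOC)[C@@H]1OC(=O)C[C@@H]1C
F3 | step 8 | (4R)-3-[(3R)-3-{2,6-bis(methoxymethoxy)-4-[(2R,3S)-3-methyl-5-oxooxolan-2-yl]phenyl}-7,7-dimethoxyheptanoyl]-4-phenyl-1,3-oxazolidin-2-one | O=C1OC[C@@H](c2ccccc2)N1C(=O)C[C@@H](CCCC(OC)OC)c1c(OCOC)cc(cc1OCOC)[C@@H]1OC(=O)C[C@@H]1C
F4 | step 11 | (1R,2S,4E,7R,14R,15S,17E,20R)-7,20-bis(4,4-dimethoxybutyl)-9,13,22,26-tetrakis(methoxymethoxy)-2,15-dimethyl[7.7]paracyclophane-4,17-diene-1,14-diol | C[C@H]1C/C=C/C[C@@H](CCCC(OC)OC)c2c(OCOC)cc(cc2OCOC)[C@H](O)[C@@H](C)C/C=C/C[C@@H](CCCC(OC)OC)c2c(OCOC)cc(cc2OCOC)[C@@H]1O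
F5 | step 11 | (1R,2S,7S,14R,15S,20S)-7,20-bis(4,4-dimethoxybutyl)-9,13,22,26-tetrakis(methoxymethoxy)-2,15-dimethyl[7.7]paracyclophane-1,14-diol | C[C@H]1CCCC[C@@H](CCCC(OC)OC)c2c(OCOC)cc(cc2OCOC)[C@H](O)[C@@H](C)CCCC[C@@H](CCCC(OC)OC)c2c(OCOC)cc(cc2OCOC)[C@@H]1O
F6 | step 11 | (1R,2S,7S,14R,15S,20S)-9,13,22,26-tetrakis(methoxymethoxy)-2,15-dimethyl-7,20-bis(4-oxobutyl)[7.7]paracyclophane-1,14-diol | C[C@H]1CCCC[C@@H](CCCC=O)c2c(OCOC)cc(cc2OCOC)[C@H](O)[C@@H](C)CCCC[C@@H](CCCC=O)c2c(OCOC)cc(cc2OCOC)[C@@H]1O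
F7 | step 11 | (1R,2S,7S,14R,15S,20S)-7,20-bis(4-hydrazinylidenebutyl)-9,13,22,26-tetrakis(methoxymethoxy)-2,15-dimethyl[7.7]paracyclophane-1,14-diol | C[C@H]1CCCC[C@@H](CCCC=NN)c2c(OCOC)cc(cc2OCOC)[C@H](O)[C@@H](C)CCCC[C@@H](CCCC=NN)c2c(OCOC)cc(cc2OCOC)[C@@H]1O
F8 | step 11 | (1R,2S,7S,14R,15S,20S)-7,20-bis(4,4-dichlorobutyl)-9,13,22,26-tetrakis(methoxymethoxy)-2,15-dimethyl[7.7]paracyclophane-1,14-diol | C[C@H]1CCCC[C@@H](CCCC(Cl)Cl)c2c(OCOC)cc(cc2OCOC)[C@H](O)[C@@H](C)CCCC[C@@H](CCCC(Cl)Cl)c2c(OCOC)cc(cc2OCOC)[C@@H]1O
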